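**Retrosynthetic overview**
- Both rings and all three stereocentres come from one cation–olefin bicyclization of an acyclic triene: C4–C5 closes ring A first, then C9–C10 closes ring B, and C3 appears directly as the ketone.
- The cyclization is started at C4 by umpolung of a tetrasubstituted silyl enol ether with a chiral diacetoxyiodoarene (the proposed new step).
- The (E)-alkene gives the trans ring fusion; the (Z)-allylic aryl ether alkene gives the axial (α) CH2OAr group at C9.
- The silyl enol ether comes from 1,4-hydrosilylation of an isopropenyl ketone; the aryl ether from a Mitsunobu reaction with umbelliferone.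
- The isopropenyl ketone comes from α′-alkylation of 3-methylbut-3-en-2-one with a C10 allylic bromide made from nerol.

Assumption: the SMILES is read literally, i.e. (5R,9R,10S) in drimane numbering (angular methyl β, H-5 α, CH2OAr α and axial); drimane numbering is used for the bicycle, and iodoarene 12 is taken as a purchasable chiral reagent.

**Route**

Step 1
Reactants: 1 nerol, (2Z)-3,7-dimethylocta-2,6-dien-1-ol
Product: 2 tert-butyl{[(2Z)-3,7-dimethylocta-2,6-dien-1-yl]oxy}dimethylsilane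
Conditions: TBSCl, imidazole, DMF, 0 °C to rt
Reagents that add atoms: tert-butyldimethylsilyl chloride, CC(C)(C)[Si](C)(C)Cl
Why: Standard silylation of a primary alcohol, which protects the hydroxyl through the oxidation and enolate steps and leaves the Z-alkene untouched.

Step 2
Reactants: 2 tert-butyl{[(2Z)-3,7-dimethylocta-2,6-dien-1-yl]oxy}dimethylsilane
Product: 3 (2E,6Z)-8-[(tert-butyldimethylsilyl)oxy]-2,6-dimethylocta-2,6-dien-1-ol
Conditions: SeO2 (0.3 equiv), t-BuOOH (70% aq., 3 equiv), salicylic acid (0.1 equiv), CH2Cl2, 0 °C to rt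
Reagents that add atoms: tert-butyl hydroperoxide, CC(C)(C)OO (oxygen relayed by selenium dioxide, O=[Se]=O)
Why: Sharpless SeO2/t-BuOOH allylic oxidation (ene reaction, then [2,3]-sigmatropic shift) occurs at the distal, more electron-rich trisubstituted alkene and selectively at its E-methyl group, giving the (E)-allylic alcohol, while the proximal alkene is deactivated by the allylic silyl ether.

Step 3
Reactants: 3 (2E,6Z)-8-[(tert-butyldimethylsilyl)oxy]-2,6-dimethylocta-2,6-dien-1-ol
Product: 4 tert-butyl{[(2Z,6E)-8-bromo-3,7-dimethylocta-2,6-dien-1-yl]oxy}dimethylsilane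
Conditions: CBr4, PPh3, CH2Cl2, 0 °C
Reagents that add atoms: carbon tetrabromide, BrC(Br)(Br)Br
Why: Appel bromination converts the primary allylic alcohol into the bromide by SN2 displacement of the alkoxyphosphonium ion at 0 °C, without allylic transposition or loss of alkene geometry.

Step 4
Reactants: 5 3-methylbut-3-en-2-one; 4 tert-butyl{[(2Z,6E)-8-bromo-3,7-dimethylocta-2,6-dien-1-yl]oxy}dimethylsilane
Product: 7 (6E,10Z)-12-[(tert-butyldimethylsilyl)oxy]-2,6,10-trimethyldodeca-1,6,10-trien-3-one, via lithium dienolate 6 (not isolated)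
Conditions: LiN(iPr)2, THF, −78 °C; then 4, DMPU, −78 to −30 °C
Reagents that add atoms: none
Why: Kinetic α′-deprotonation of the enone gives the cross-conjugated lithium dienolate, which C-alkylates the reactive primary allylic bromide (enolate SN2 alkylation) with both alkene geometries unchanged.

Step 5
Reactants: 7 (6E,10Z)-12-[(tert-butyldimethylsilyl)oxy]-2,6,10-trimethyldodeca-1,6,10-trien-3-one
Product: 8 (6E,10Z)-12-hydroxy-2,6,10-trimethyldodeca-1,6,10-trien-3-one
Conditions: HF·pyridine, THF–pyridine, 0 °C to rt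
Reagents that add atoms: none
Why: Fluoride desilylation of the primary silyl ether under mildly acidic conditions that do not enolize or add to the isopropenyl ketone.

Step 6
Reactants: 8 (6E,10Z)-12-hydroxy-2,6,10-trimethyldodeca-1,6,10-trien-3-one; 9 umbelliferone, 7-hydroxy-2H-chromen-2-one
Product: 10 7-{[(2Z,6E)-3,7,11-trimethyl-10-oxododeca-2,6,11-trien-1-yl]oxy}-2H-chromen-2-one
Conditions: DIAD and PPh3 premixed, THF, 0 °C; then 8 and 9, 0 °C to rt
Reagents that add atoms: none
Why: Mitsunobu etherification, in which the acidic phenol (pKa about 7.7) displaces the primary allylic alkoxyphosphonium ion by SN2 so that the Z-alkene is retained, and the preformed betaine keeps free phosphine away from the enone.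

Step 7
Reactants: 10 7-{[(2Z,6E)-3,7,11-trimethyl-10-oxododeca-2,6,11-trien-1-yl]oxy}-2H-chromen-2-one
Product: 11 7-{[(2Z,6E)-3,7,11-trimethyl-10-[(triethylsilyl)oxy]dodeca-2,6,10-trien-1-yl]oxy}-2H-chromen-2-one
Conditions: Et3SiH (1.2 equiv), RhCl(PPh3)3 (1 mol %), toluene, 50 °C
Reagents that add atoms: triethylsilane, CC[SiH](CC)CC
Why: Rhodium-catalysed 1,4-hydrosilylation of the s-cis enone with a monohydrosilane delivers the tetrasubstituted silyl enol ether regiospecifically (no E/Z issue, since the enol carbon carries two methyl groups), while the less reactive coumarin lactone and the trisubstituted alkenes are left alone.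

Step 8
Reactants: 12 2,2'-[(2-iodo-1,3-phenylene)bis(oxy)]bis[N-(2,4,6-trimethylphenyl)propanamide]
Product: 13 2,2'-{[2-(diacetoxyiodo)-1,3-phenylene]bis(oxy)}bis[N-(2,4,6-trimethylphenyl)propanamide]
Conditions: CH3CO3H (35% in AcOH), AcOH, 30 °C; crystallize
Reagents that add atoms: peracetic acid, CC(=O)OO; acetic acid, CC(=O)O
Why: Classical peracid oxidation of an aryl iodide to the (diacetoxyiodo)arene (trivalent iodine), which does not touch the lactamide stereocentres.

Step 9
Reactants: 11 7-{[(2Z,6E)-3,7,11-trimethyl-10-[(triethylsilyl)oxy]dodeca-2,6,10-trien-1-yl]oxy}-2H-chromen-2-one; 13 2,2'-{[2-(diacetoxyiodo)-1,3-phenylene]bis(oxy)}bis[N-(2,4,6-trimethylphenyl)propanamide]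
Product: 15 7-{[(1R,4aR,8aS)-2,5,5,8a-tetramethyl-6-oxo-1,4,4a,5,6,7,8,8a-octahydronaphthalen-1-yl]methoxy}-2H-chromen-2-one, via iodine-bound enolate 14 (not isolated)
Conditions: 13 (1.1 equiv, as the enantiomer that delivers 15), BF3·OEt2 (1.5 equiv), CH2Cl2, −78 °C; then 11, −78 to −40 °C; aq. NaHCO3
Reagents that add atoms: none
Why: Proposed new method: an enolonium-initiated, reagent-controlled enantioselective polyene bicyclization, in which ligand exchange of the silyl enol ether on the BF3-activated chiral diacetoxyiodoarene gives the O-bound trivalent-iodine enolate 14, whose α-carbon (C4) is an umpoled tertiary electrophile; the (E)-alkene attacks C4 through a chair transition state as the aryl iodide leaves and C3=O forms (SN2′-type, closing ring A with anti addition and hence the trans ring fusion at C5/C10), the C10 cation is captured by the (Z)-alkene in a second chair (closing ring B with the CH2OAr group axial and α at C9), and the C8 cation loses the axial C7 proton to acetate to give the Δ7 alkene, while the chiral lactamide arms of the iodane shield one face of the planar enol and so fix the absolute sense (5R,9R,10S); the closest known reaction types are umpolung α-functionalization of silyl enol ethers through hypervalent-iodine enolonium species with π-nucleophiles, enantioselective ketone α-oxygenation with lactate-derived chiral aryl iodanes, and Stork–Eschenmoser cation–olefin polycyclization.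

**Compound list**

1 | nerol, (2Z)-3,7-dimethylocta-2,6-dien-1-ol | CC(C)=CCC/C(C)=C\CO | starting material
2 | tert-butyl{[(2Z)-3,7-dimethylocta-2,6-dien-1-yl]oxy}dimethylsilane | CC(C)=CCC/C(C)=C\CO[Si](C)(C)C(C)(C)C | intermediate
3 | (2E,6Z)-8-[(tert-butyldimethylsilyl)oxy]-2,6-dimethylocta-2,6-dien-1-ol | OC/C(C)=C/CC/C(C)=C\CO[Si](C)(C)C(C)(C)C | intermediate
4 | tert-butyl{[(2Z,6E)-8-bromo-3,7-dimethylocta-2,6-dien-1-yl]oxy}dimethylsilane | BrC/C(C)=C/CC/C(C)=C\CO[Si](C)(C)C(C)(C)C | intermediate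
5 | 3-methylbut-3-en-2-one | CC(=O)C(C)=C | starting material
6 | lithium 3-methylbuta-1,3-dien-2-olate (not isolated) | [Li]OC(=C)C(C)=C | intermediate
7 | (6E,10Z)-12-[(tert-butyldimethylsilyl)oxy]-2,6,10-trimethyldodeca-1,6,10-trien-3-one | C=C(C)C(=O)CC/C(C)=C/CC/C(C)=C\CO[Si](C)(C)C(C)(C)C | intermediate
8 | (6E,10Z)-12-hydroxy-2,6,10-trimethyldodeca-1,6,10-trien-3-one | C=C(C)C(=O)CC/C(C)=C/CC/C(C)=C\CO | intermediate
9 | umbelliferone, 7-hydroxy-2H-chromen-2-one | Oc1ccc2ccc(=O)oc2c1 | starting material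
10 | 7-{[(2Z,6E)-3,7,11-trimethyl-10-oxododeca-2,6,11-trien-1-yl]oxy}-2H-chromen-2-one | C=C(C)C(=O)CC/C(C)=C/CC/C(C)=C\COc1ccc2ccc(=O)oc2c1 | intermediate
11 | 7-{[(2Z,6E)-3,7,11-trimethyl-10-[(triethylsilyl)oxy]dodeca-2,6,10-trien-1-yl]oxy}-2H-chromen-2-one | CC(C)=C(O[Si](CC)(CC)CC)CC/C(C)=C/CC/C(C)=C\COc1ccc2ccc(=O)oc2c1 | intermediate
12 | 2,2'-[(2-iodo-1,3-phenylene)bis(oxy)]bis[N-(2,4,6-trimethylphenyl)propanamide] (one enantiomer, C2-symmetric; lactamide stereocentres left unspecified in the SMILES of 12–14) | Ic1c(OC(C)C(=O)Nc2c(C)cc(C)cc2C)cccc1OC(C)C(=O)Nc1c(C)cc(C)cc1C | starting material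
13 | 2,2'-{[2-(diacetoxyiodo)-1,3-phenylene]bis(oxy)}bis[N-(2,4,6-trimethylphenyl)propanamide] | CC(=O)OI(OC(C)=O)c1c(OC(C)C(=O)Nc2c(C)cc(C)cc2C)cccc1OC(C)C(=O)Nc1c(C)cc(C)cc1C | intermediate
14 | O-bound trivalent-iodine enolate of 10: 7-{[(2Z,6E)-10-({acetoxy[2,6-bis({1-oxo-1-[(2,4,6-trimethylphenyl)amino]propan-2-yl}oxy)phenyl]iodanyl}oxy)-3,7,11-trimethyldodeca-2,6,10-trien-1-yl]oxy}-2H-chromen-2-one (not isolated) | CC(C)=C(OI(OC(C)=O)c1c(OC(C)C(=O)Nc2c(C)cc(C)cc2C)cccc1OC(C)C(=O)Nc1c(C)cc(C)cc1C)CC/C(C)=C/CC/C(C)=C\COc1ccc2ccc(=O)oc2c1 | intermediate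
15 | 7-{[(1R,4aR,8aS)-2,5,5,8a-tetramethyl-6-oxo-1,4,4a,5,6,7,8,8a-octahydronaphthalen-1-yl]methoxy}-2H-chromen-2-one | CC1=CC[C@H]2C(C)(C)C(=O)CC[C@]2(C)[C@@H]1COc1ccc2ccc(=O)oc2c1 | target

**Step count and risks**

Total step count: 9 (eight on the main line plus the preparation of reagent 13). Longest linear sequence: 8 (steps 1–7 and 9, from nerol).

The three steps most likely to fail:

Step 9 (the proposed new step). Likely failure modes are protodesilylation of 11 to the isopropyl ketone, arrest after ring A, formation of the exocyclic Δ8(12) alkene isomer, and insufficient enantioselectivity. The sense of induction by the reagent must be confirmed by chiral HPLC and optical rotation, and the crystalline product can be enriched by recrystallization. The fallback uses known reactions only, sets out from 11 and comes back at 15. Rubottom oxidation of 11 (mCPBA, NaHCO3, CH2Cl2, −20 °C) gives 7-{[(2Z,6E)-3,7,11-trimethyl-10-oxo-11-[(triethylsilyl)oxy]dodeca-2,6-dien-1-yl]oxy}-2H-chromen-2-one F1. Corey–Bakshi–Shibata reduction ((S)-2-methyl-CBS-oxazaborolidine, catecholborane, toluene, −78 °C), in which the silyloxy-tert-alkyl group acts as the large substituent, gives 7-{[(2Z,6E,10R)-10-hydroxy-3,7,11-trimethyl-11-[(triethylsilyl)oxy]dodeca-2,6-dien-1-yl]oxy}-2H-chromen-2-one F2. Mesylation (MsCl, Et3N, CH2Cl2, 0 °C) gives (3R,6E,10Z)-2,6,10-trimethyl-12-[(2-oxo-2H-chromen-7-yl)oxy]-2-[(triethylsilyl)oxy]dodeca-6,10-dien-3-yl methanesulfonate F3. Fluoride (Bu4NF, THF, 0 °C) frees the tertiary alkoxide, which closes with inversion to 7-{[(2Z,6E)-9-[(2S)-3,3-dimethyloxiran-2-yl]-3,7-dimethylnona-2,6-dien-1-yl]oxy}-2H-chromen-2-one F4. Classical epoxide-initiated polyene cyclization (MeAlCl2, CH2Cl2, −78 °C), with the same alkene geometries controlling C5, C9 and C10, gives 7-{[(1R,4aR,6S,8aS)-6-hydroxy-2,5,5,8a-tetramethyl-1,4,4a,5,6,7,8,8a-octahydronaphthalen-1-yl]methoxy}-2H-chromen-2-one F5. Dess–Martin oxidation of the C3 alcohol then gives 15.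

Step 4 (alkylation of the enone dienolate). The dienolate of 5 can add to unreacted enone or polymerize before it is alkylated. The fallback sets out from 4 and comes back at 7. The lithium enolate of N-methoxy-N-methylacetamide (LiN(iPr)2, THF, −78 °C) is alkylated with 4 to give (4E,8Z)-10-[(tert-butyldimethylsilyl)oxy]-N-methoxy-N,4,8-trimethyldeca-4,8-dienamide F6. Addition of CH2=C(CH3)MgBr (THF, 0 °C) to this Weinreb amide then gives 7 without over-addition.

Step 7 (1,4-hydrosilylation in the presence of the coumarin). The rhodium hydride may also reduce the coumarin C3=C4 bond or give some 1,2-hydrosilylation. The fallback postpones the coumarin to the end; it sets out from 7 and comes back at 15. Hydrosilylation of 7 (Et3SiH, RhCl(PPh3)3) gives tert-butyl{[(2Z,6E)-3,7,11-trimethyl-10-[(triethylsilyl)oxy]dodeca-2,6,10-trien-1-yl]oxy}dimethylsilane F7. The bicyclization of step 9 with the appropriate enantiomer of 13 and BF3·OEt2 gives (4aS,5R,8aR)-5-{[(tert-butyldimethylsilyl)oxy]methyl}-1,1,4a,6-tetramethyl-3,4,4a,5,8,8a-hexahydronaphthalen-2(1H)-one F8. Desilylation (HF·pyridine, THF) gives (4aS,5R,8aR)-5-(hydroxymethyl)-1,1,4a,6-tetramethyl-3,4,4a,5,8,8a-hexahydronaphthalen-2(1H)-one F9. A Mitsunobu reaction of this alcohol with 9 (PPh3, DIAD, THF) then gives 15.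

**Further compounds**

F1 | step 9 | 7-{[(2Z,6E)-3,7,11-trimethyl-10-oxo-11-[(triethylsilyl)oxy]dodeca-2,6-dien-1-yl]oxy}-2H-chromen-2-one | CC(C)(O[Si](CC)(CC)CC)C(=O)CC/C(C)=C/CC/C(C)=C\COc1ccc2ccc(=O)oc2c1
F2 | step 9 | 7-{[(2Z,6E,10R)-10-hydroxy-3,7,11-trimethyl-11-[(triethylsilyl)oxy]dodeca-2,6-dien-1-yl]oxy}-2H-chromen-2-one | CC(C)(O[Si](CC)(CC)CC)[C@H](O)CC/C(C)=C/CC/C(C)=C\COc1ccc2ccc(=O)oc2c1
F3 | step 9 | (3R,6E,10Z)-2,6,10-trimethyl-12-[(2-oxo-2H-chromen-7-yl)oxy]-2-[(triethylsilyl)oxy]dodeca-6,10-dien-3-yl methanesulfonate | CC(C)(O[Si](CC)(CC)CC)[C@H](OS(C)(=O)=O)CC/C(C)=C/CC/C(C)=C\COc1ccc2ccc(=O)oc2c1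
F4 | step 9 | 7-{[(2Z,6E)-9-[(2S)-3,3-dimethyloxiran-2-yl]-3,7-dimethylnona-2,6-dien-1-yl]oxy}-2H-chromen-2-one | CC1(C)O[C@H]1CC/C(C)=C/CC/C(C)=C\COc1ccc2ccc(=O)oc2c1
F5 | step 9 | 7-{[(1R,4aR,6S,8aS)-6-hydroxy-2,5,5,8a-tetramethyl-1,4,4a,5,6,7,8,8a-octahydronaphthalen-1-yl]methoxy}-2H-chromen-2-one | CC1=CC[C@H]2C(C)(C)[C@@H](O)CC[C@]2(C)[C@@H]1COc1ccc2ccc(=O)oc2c1
F6 | step 4 | (4E,8Z)-10-[(tert-butyldimethylsilyl)oxy]-N-methoxy-N,4,8-trimethyldeca-4,8-dienamide | CON(C)C(=O)CC/C(C)=C/CC/C(C)=C\CO[Si](C)(C)C(C)(C)C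
F7 | step 7 | tert-butyl{[(2Z,6E)-3,7,11-trimethyl-10-[(triethylsilyl)oxy]dodeca-2,6,10-trien-1-yl]oxy}dimethylsilane | CC(C)=C(O[Si](CC)(CC)CC)CC/C(C)=C/CC/C(C)=C\CO[Si](C)(C)C(C)(C)C
F8 | step 7 | (4aS,5R,8aR)-5-{[(tert-butyldimethylsilyl)oxy]methyl}-1,1,4a,6-tetramethyl-3,4,4a,5,8,8a-hexahydronaphthalen-2(1H)-one | CC1=CC[C@H]2C(C)(C)C(=O)CC[C@]2(C)[C@@H]1CO[Si](C)(C)C(C)(C)C
F9 | step 7 | (4aS,5R,8aR)-5-(hydroxymethyl)-1,1,4a,6-tetramethyl-3,4,4a,5,8,8a-hexahydronaphthalen-2(1H)-one | CC1=CC[C@H]2C(C)(C)C(=O)CC[C@]2(C)[C@@H]1CO
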